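The catalyst charge in this flask is small, 40 mM against 0.40 M of each substrate, and two chemists disagree about what so small a charge can do to the excess of right-handed substrate over left-handed substrate.

the same everywhere: left-handed substrate 0.40 M; right-handed substrate 0.40 M; free catalyst 40 mM
- zeta: partner 0.32 M; protic impurity 0.20 M; run made earlier
- theta: partner 0.32 M; protic impurity 0.80 M; run made earlier
- flask: partner 0.320 M; protic impurity 0.400 M; time 25 h

| run | time / h | right-handed substrate / % | left-handed substrate / % | left-handed product / % |
|---|---|---|---|---|
| zeta | 2.00 | 39.5 | 45.3 | 4.2 |
| zeta | 5.00 | 34.3 | 42.9 | 7.1 |
| zeta | 10.0 | 29.3 | 40.5 | 10.0 |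
| zeta | 25.0 | 27.2 | 39.3 | 10.3 |
| theta | 3.00 | 38.8 | 45.2 | 4.2 |
| theta | 8.00 | 36.4 | 44.0 | 5.5 |
| theta | 15.0 | 34.7 | 43.8 | 6.4 |
| theta | 25.0 | 35.1 | 44.2 | 6.4 |

(each reading ± 0.3 percentage points)

1. whether the excess of right-handed substrate over left-handed substrate among what is left of the two reaches 90% by 25 h (no / yes)
2. the highest excess of right-handed substrate over left-handed substrate among what is left of the two up to 25 h

- free catalyst is single-handed; left-handed substrate and right-handed substrate are mirror images of each other, charged as a racemate, each of them at the stated concentration

The first chemist reads the runs as a kinetic resolution. At its first reading, zeta holds less right-handed substrate than left-handed substrate, an excess of −6.84%, and theta opens at −7.62%. The selectivity factor therefore favours consuming right-handed substrate, so she places the top at the racemic start.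

The second chemist points out that no reading comes before the first one, and that a catalyst can hold substrate before any product appears. In zeta's first reading, the left-handed substrate lost exceeds the left-handed product by 0.5 percentage points, a reading hardly clear of its scatter of 0.3 points.

He reckons in two rounds, supposing that each catalyst holds one left-handed substrate and that nothing has reacted yet. The first round sets the catalyst against both substrates charged, which gives 5.00%. But the held substrate no longer counts among what is left of the two, so he takes it off the total and divides by what remains. This gives 5.26%, the binding ceiling: the excess that the catalyst charge can produce by holding left-handed substrate. He expects the top near it.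

That ceiling lies far below the 90% wanted, and the later readings stay negative. My own reckoning is therefore no for the level, with a top between the racemic start and the ceiling.

The forecast sides with the first chemist, answering no with a top of 0%, between 0% and 1%, because “Right-over-left excess is negative throughout”.

The flask gives no, with a top of 1.19%, about a quarter of the ceiling.

    free catalyst + left-handed substrate ⇌ catalyst intermediate A (K = 0.941 M⁻¹, k = 13.9 M⁻¹ min⁻¹)
    free catalyst ⇌ dormant form (K = 0.380, k = 0.00182 min⁻¹)
    partner + catalyst intermediate A → free catalyst + left-handed product (k = 0.231 M⁻¹ min⁻¹)
    free catalyst + right-handed substrate ⇌ catalyst intermediate B (K = 7.30 M⁻¹, k = 0.409 M⁻¹ min⁻¹)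
    partner + catalyst intermediate B → free catalyst + right-handed product (k = 0.0907 M⁻¹ min⁻¹)
    partner + protic impurity → quenched reagent (k = 0.00508 M⁻¹ min⁻¹)

The second chemist's view therefore has its region in the opening of the flask, where the excess rises above the racemic start, but by 2.50 h it stands at −7.06%. The ceiling is reckoned from the catalyst and substrate charges, so the neighbouring flask with 1.3 M of partner has the same 5.26%, and the same share puts its top at about a quarter of that. The neighbour stores a top of 1.22%, and at 25.0 h it holds 3.68% left-handed substrate against 0.502% right-handed substrate.

(The runs were computed from invented constants.)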